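**Strategy.** Everything rests on building the 4-hydroxy-2-pyranone ring last. Coumarin C3 is the α-carbon of both the C4 aryl ketone and the C2 lactone carbonyl, so C2 is disconnected as a carbonate carbon. The key step, an anionic O→C methoxycarbonyl transfer/lactonisation (Baker–Venkataraman type), forms C2–C3 and closes ring O1–C2–C3–C4–C4a–C8a in one operation. Its precursor is an o-(methoxycarbonyloxy)aryl ketone whose α-carbon already carries the complete (E,E,E)-ω-benzoyloxyfarnesyl chain, attached earlier by ketone-enolate SN2 alkylation. The ambident 4-hydroxycoumarin (C3/O4/O2) therefore never meets an allylic electrophile, which avoids the usual first draw, C3-farnesylation of preformed 4-hydroxycoumarin.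

Key step: step 5

Remark: the target has no stereogenic centre, so "single enantiomer" is taken to mean the single geometric isomer with all three trisubstituted alkenes E; these are the only stereochemical elements to control. (2E,6E)-Farnesyl bromide is taken as a catalogue compound.

**Step 1**
Reactants: 1 (2E,6E)-farnesyl bromide; 2 2′-hydroxyacetophenone
Product: 4 (4E,8E)-1-(2-hydroxyphenyl)-5,9,13-trimethyltetradeca-4,8,12-trien-1-one, via dilithium enolate-phenoxide 3 (not isolated)
Conditions: LDA (2.1 equiv per 2), THF, −78 to 0 °C; then 1 (limiting), DMPU, −78 to −20 °C; aq. NH4Cl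
Reagents that add atoms: none
Why: Hauser-type dianion alkylation, in which the lithium phenoxide is inert in THF and only the more basic methyl-ketone enolate carbon attacks the primary allylic bromide by SN2 (no SN2′, no ionisation), so the future C3–C1′ bond is made at carbon only and the 2E,6E alkenes of 1 are carried over unchanged.

**Step 2**
Reactants: 4 (4E,8E)-1-(2-hydroxyphenyl)-5,9,13-trimethyltetradeca-4,8,12-trien-1-one; 5 methyl chloroformate
Product: 6 methyl 2-[(4E,8E)-5,9,13-trimethyltetradeca-4,8,12-trienoyl]phenyl carbonate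
Conditions: ClCO2Me (1.3 equiv), pyridine, CH2Cl2, 0 °C to rt
Reagents that add atoms: methyl chloroformate (compound 5), COC(=O)Cl
Why: Routine O-acylation of a phenol with a chloroformate, which puts the future C2 carbon on the phenol oxygen and masks the phenol for the next two steps.

**Step 3**
Reactants: 6 methyl 2-[(4E,8E)-5,9,13-trimethyltetradeca-4,8,12-trienoyl]phenyl carbonate
Product: 7 methyl 2-[(4E,8E,12E)-14-hydroxy-5,9,13-trimethyltetradeca-4,8,12-trienoyl]phenyl carbonate
Conditions: SeO2 (0.3 equiv), salicylic acid (0.1 equiv), t-BuOOH (3 equiv), CH2Cl2, 0 °C to rt, stopped before full conversion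
Reagents that add atoms: tert-butyl hydroperoxide, CC(C)(C)OO (terminal oxidant; the oxygen is relayed by catalytic selenium dioxide, O=[Se]=O)
Why: Catalytic SeO2/t-BuOOH allylic hydroxylation (ene reaction, then [2,3]-sigmatropic shift of the allylseleninic acid) should favour the most electron-rich and least hindered terminal isopropylidene and oxidise its methyl group trans to the chain, which sets the 12E alkene; the ketone α-position is not attacked at this temperature.

**Step 4**
Reactants: 7 methyl 2-[(4E,8E,12E)-14-hydroxy-5,9,13-trimethyltetradeca-4,8,12-trienoyl]phenyl carbonate; 8 benzoyl chloride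
Product: 9 (2E,6E,10E)-14-[2-(methoxycarbonyloxy)phenyl]-2,6,10-trimethyl-14-oxotetradeca-2,6,10-trien-1-yl benzoate
Conditions: BzCl (1.2 equiv), pyridine, CH2Cl2, 0 °C
Reagents that add atoms: benzoyl chloride (compound 8), O=C(Cl)c1ccccc1
Why: Standard acylation of a primary allylic alcohol at oxygen (the allylic C–O bond is not broken, so geometry is kept); DMAP is left out so that no acyl-transfer catalyst can shuttle the aryl carbonate onto the alcohol.

**Step 5**
Reactants: 9 (2E,6E,10E)-14-[2-(methoxycarbonyloxy)phenyl]-2,6,10-trimethyl-14-oxotetradeca-2,6,10-trien-1-yl benzoate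
Product: 12 E-ω-benzoyloxyferulenol, via lithium enolate 10 (not isolated), via keto ester phenoxide 11 (not isolated)
Conditions: LiHMDS (1.2 equiv), THF, −78 °C to rt; then 1 M HCl, 0 °C
Reagents that add atoms: none
Why: LiHMDS removes a proton from the only enolisable position (the ketone α-CH2; neither the carbonate nor the benzoate has an α-hydrogen), and the enolate carbon of 10 adds to the ortho carbonate carbonyl through a six-membered transition state (6-(enolendo)-exo-trig), forming C2–C3. Collapse of the adduct with loss of the phenoxide should give β-keto ester 11, whose phenoxide closes the lactone by 6-exo-trig attack on the methyl ester with loss of methoxide; direct loss of methoxide from the first adduct leads to the same ring. The closest known reactions are the carbonate and carbamate variants of the Baker–Venkataraman rearrangement that turn o-acylaryl carbonates into 4-hydroxycoumarins, and the classical dialkyl carbonate/base annulation of o-hydroxyaryl ketones. No stereocentre is formed, since C3 ends as an sp2 carbon of the 4-hydroxycoumarin enol, and the three E alkenes are remote from the anion and should stay untouched. The step needs chemoselectivity for the carbonate over the ω-benzoate and C- over O-acyl transfer: the first is secured by the intramolecular six-membered transition state against an intermolecular Claisen reaction, the second by the irreversible deprotonation of the acidic product (pKa about 4–5), which also consumes the one equivalent of methoxide released before it can attack the benzoate.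

**Compound list**

1 | (2E,6E)-farnesyl bromide, (2E,6E)-1-bromo-3,7,11-trimethyldodeca-2,6,10-triene | CC(C)=CCC/C(C)=C/CC/C(C)=C/CBr | starting material
2 | 2′-hydroxyacetophenone | CC(=O)c1ccccc1O | starting material
3 | dilithium enolate-phenoxide of 2′-hydroxyacetophenone | [Li+].[Li+].C=C([O-])c1ccccc1[O-] | intermediate
4 | (4E,8E)-1-(2-hydroxyphenyl)-5,9,13-trimethyltetradeca-4,8,12-trien-1-one | CC(C)=CCC/C(C)=C/CC/C(C)=C/CCC(=O)c1ccccc1O | intermediate
5 | methyl chloroformate | COC(=O)Cl | starting material
6 | methyl 2-[(4E,8E)-5,9,13-trimethyltetradeca-4,8,12-trienoyl]phenyl carbonate | COC(=O)Oc1ccccc1C(=O)CC/C=C(\C)CC/C=C(\C)CCC=C(C)C | intermediate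
7 | methyl 2-[(4E,8E,12E)-14-hydroxy-5,9,13-trimethyltetradeca-4,8,12-trienoyl]phenyl carbonate | COC(=O)Oc1ccccc1C(=O)CC/C=C(\C)CC/C=C(\C)CC/C=C(\C)CO | intermediate
8 | benzoyl chloride | O=C(Cl)c1ccccc1 | starting material
9 | (2E,6E,10E)-14-[2-(methoxycarbonyloxy)phenyl]-2,6,10-trimethyl-14-oxotetradeca-2,6,10-trien-1-yl benzoate | COC(=O)Oc1ccccc1C(=O)CC/C=C(\C)CC/C=C(\C)CC/C=C(\C)COC(=O)c1ccccc1 | intermediate
10 | lithium enolate of 9 at the aryl ketone (enolate geometry immaterial) | [Li+].COC(=O)Oc1ccccc1C([O-])=CC/C=C(\C)CC/C=C(\C)CC/C=C(\C)COC(=O)c1ccccc1 | intermediate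
11 | lithium 2-[(4E,8E,12E)-14-(benzoyloxy)-2-(methoxycarbonyl)-5,9,13-trimethyltetradeca-4,8,12-trienoyl]phenoxide (transient, racemic at C2, centre erased on enolisation) | [Li+].[O-]c1ccccc1C(=O)C(C(=O)OC)C/C=C(\C)CC/C=C(\C)CC/C=C(\C)COC(=O)c1ccccc1 | intermediate
12 | E-ω-benzoyloxyferulenol, (2E,6E,10E)-12-(4-hydroxy-2-oxo-2H-chromen-3-yl)-2,6,10-trimethyldodeca-2,6,10-trien-1-yl benzoate | C/C(=C\CC/C(C)=C/Cc1c(O)c2ccccc2oc1=O)CC/C=C(\C)COC(=O)c1ccccc1 | target

**Totals.** Total step count: 5. Longest linear sequence: 5 steps (1 → 4 → 6 → 7 → 9 → 12).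

**Steps most likely to fail**

1. Step 3. The risk is poor site selectivity of the allylic oxidation among three trisubstituted alkenes (competing hydroxylation at the internal allylic CH2 groups) and over-oxidation to the enal, which cannot be reduced back cleanly beside the aryl ketone. Fallback (sets out from 1, returns at 9): the oxidation is moved to the farnesyl ester, where the C2 alkene is deactivated by the allylic acetate, no ketone is present, and the benzoate is in place before the coupling. Bromide 1 with KOAc in DMF should give (2E,6E)-farnesyl acetate F1. SeO2/t-BuOOH, followed by NaBH4 to return any enal, should give (2E,6E,10E)-12-hydroxy-3,7,11-trimethyldodeca-2,6,10-trien-1-yl acetate F2. BzCl/pyridine should give (2E,6E,10E)-12-acetoxy-2,6,10-trimethyldodeca-2,6,10-trien-1-yl benzoate F3. K2CO3 in MeOH at 0 °C, where the acetate is cleaved faster than the benzoate, should give (2E,6E,10E)-12-hydroxy-2,6,10-trimethyldodeca-2,6,10-trien-1-yl benzoate F4. MsCl/Et3N then LiBr in THF should give (2E,6E,10E)-12-bromo-2,6,10-trimethyldodeca-2,6,10-trien-1-yl benzoate F5. Alkylation of dianion 3 with F5 under the conditions of step 1 should give (2E,6E,10E)-14-(2-hydroxyphenyl)-2,6,10-trimethyl-14-oxotetradeca-2,6,10-trien-1-yl benzoate F6, and ClCO2Me/pyridine as in step 2 should then give 9.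

2. Step 5. The risk is cleavage or migration of the ω-benzoate by liberated methoxide or by the enolate, or stalling of the sequence at the open keto ester stage. Fallback (sets out from 7, returns at 12): the ring closure is run on a substrate without a second ester, and the benzoate is introduced last. Alcohol 7 with TBSOTf/2,6-lutidine at −78 °C should give methyl 2-[(4E,8E,12E)-14-(tert-butyldimethylsilyloxy)-5,9,13-trimethyltetradeca-4,8,12-trienoyl]phenyl carbonate F7. LiHMDS as in step 5 should give 3-[(2E,6E,10E)-12-(tert-butyldimethylsilyloxy)-3,7,11-trimethyldodeca-2,6,10-trien-1-yl]-4-hydroxycoumarin F8. HF·pyridine in THF should give E-ω-hydroxyferulenol F9. Exhaustive benzoylation (BzCl, 2.5 equiv, pyridine) should give 3-[(2E,6E,10E)-12-(benzoyloxy)-3,7,11-trimethyldodeca-2,6,10-trien-1-yl]-2-oxo-2H-chromen-4-yl benzoate F10. Its enol benzoate is a vinylogous mixed anhydride and should be removed selectively by morpholine (1.1 equiv, THF, 0 °C) to give 12.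

3. Step 1. The risk is proton exchange between product and dianion leading to dialkylation, or sluggish alkylation of the aggregated dianion with competing O-alkylation. Fallback (sets out from 1, returns at 4): the aryl ketone is made by forming the aryl–acyl bond instead of the Cα–Cβ bond. Bromide 1 with the lithium enolate of N-methoxy-N-methylacetamide (LDA, THF, −78 °C) should give (4E,8E)-N-methoxy-N,5,9,13-tetramethyltetradeca-4,8,12-trienamide F11. Addition of 2-(methoxymethoxy)phenyllithium (from (methoxymethoxy)benzene by ortho-lithiation with n-BuLi/TMEDA) should give (4E,8E)-1-[2-(methoxymethoxy)phenyl]-5,9,13-trimethyltetradeca-4,8,12-trien-1-one F12. Mild acid (PPTS, MeOH, 50 °C) should remove the MOM group to give 4.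

**Further compounds**

F1 | step 3 | (2E,6E)-farnesyl acetate | CC(C)=CCC/C(C)=C/CC/C(C)=C/COC(C)=O
F2 | step 3 | (2E,6E,10E)-12-hydroxy-3,7,11-trimethyldodeca-2,6,10-trien-1-yl acetate | CC(=O)OC/C=C(\C)CC/C=C(\C)CC/C=C(\C)CO
F3 | step 3 | (2E,6E,10E)-12-acetoxy-2,6,10-trimethyldodeca-2,6,10-trien-1-yl benzoate | CC(=O)OC/C=C(\C)CC/C=C(\C)CC/C=C(\C)COC(=O)c1ccccc1
F4 | step 3 | (2E,6E,10E)-12-hydroxy-2,6,10-trimethyldodeca-2,6,10-trien-1-yl benzoate | OC/C=C(\C)CC/C=C(\C)CC/C=C(\C)COC(=O)c1ccccc1
F5 | step 3 | (2E,6E,10E)-12-bromo-2,6,10-trimethyldodeca-2,6,10-trien-1-yl benzoate | BrC/C=C(\C)CC/C=C(\C)CC/C=C(\C)COC(=O)c1ccccc1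
F6 | step 3 | (2E,6E,10E)-14-(2-hydroxyphenyl)-2,6,10-trimethyl-14-oxotetradeca-2,6,10-trien-1-yl benzoate | Oc1ccccc1C(=O)CC/C=C(\C)CC/C=C(\C)CC/C=C(\C)COC(=O)c1ccccc1
F7 | step 5 | methyl 2-[(4E,8E,12E)-14-(tert-butyldimethylsilyloxy)-5,9,13-trimethyltetradeca-4,8,12-trienoyl]phenyl carbonate | COC(=O)Oc1ccccc1C(=O)CC/C=C(\C)CC/C=C(\C)CC/C=C(\C)CO[Si](C)(C)C(C)(C)C
F8 | step 5 | 3-[(2E,6E,10E)-12-(tert-butyldimethylsilyloxy)-3,7,11-trimethyldodeca-2,6,10-trien-1-yl]-4-hydroxycoumarin | O=c1oc2ccccc2c(O)c1C/C=C(\C)CC/C=C(\C)CC/C=C(\C)CO[Si](C)(C)C(C)(C)C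
F9 | step 5 | E-ω-hydroxyferulenol, 4-hydroxy-3-[(2E,6E,10E)-12-hydroxy-3,7,11-trimethyldodeca-2,6,10-trien-1-yl]coumarin | O=c1oc2ccccc2c(O)c1C/C=C(\C)CC/C=C(\C)CC/C=C(\C)CO
F10 | step 5 | 3-[(2E,6E,10E)-12-(benzoyloxy)-3,7,11-trimethyldodeca-2,6,10-trien-1-yl]-2-oxo-2H-chromen-4-yl benzoate | O=c1oc2ccccc2c(OC(=O)c2ccccc2)c1C/C=C(\C)CC/C=C(\C)CC/C=C(\C)COC(=O)c1ccccc1
F11 | step 1 | (4E,8E)-N-methoxy-N,5,9,13-tetramethyltetradeca-4,8,12-trienamide | CC(C)=CCC/C(C)=C/CC/C(C)=C/CCC(=O)N(C)OC
F12 | step 1 | (4E,8E)-1-[2-(methoxymethoxy)phenyl]-5,9,13-trimethyltetradeca-4,8,12-trien-1-one | COCOc1ccccc1C(=O)CC/C=C(\C)CC/C=C(\C)CCC=C(C)C
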